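## The problem

Compound 21 is a cyclohexenone (ring atoms C3a, C4, C5, C6, C7, C7a) whose enol-ether oxygen on C3a and tertiary oxygen on C7a are bridged by one methylene, so a 1,3-dioxolane is fused across C3a–C7a and the C5 carbonyl is a vinylogous ester. C7a is a fully substituted, oxygenated stereocentre (R) and carries the side chain whose first carbon, C8, is also stereogenic (S). This contiguous pair is the main stereochemical problem: acyclic induction from one to the other is unreliable, so both are best written in one stereospecific event. The third centre, C6 (R, allyl), is 1,3 to C7a and α to the ketone. It can epimerise, but in the final enone the flat dioxolane–enone unit holds the C7a–O bond in the ring plane and the side chain axial, so an equatorial allyl group trans to the side chain should be the thermodynamic arrangement. C3a is trigonal in 21, so its configuration in intermediates is only a control element. The groups that limit the chemistry are the β-alkoxy carbonyl relationship between C5 and O3 (base opens the acetal by E1cB), the vinylogous ester, the terminal alkene and the electron-rich trimethoxyarene. The feature that allows a short ring synthesis is the 1,4-relationship between the C5 carbonyl and the middle carbon of the allyl group. If that carbon is an ester, C5–C6 is the bond formed when an acyl anion equivalent at C5 adds to the β-carbon of an acrylate, and a cis-dioxolane on C3a/C7a holds the aldehyde arm (C4–C5) and the acrylate arm (C7–C6) on one face.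

## Retrosynthesis

**C3a=C4 (21 ⇒ 20 ⇒ 19).** The last operation removes two hydrogens across C3a–C4. Closing the dioxolane last on a hydroxy dione would give up the preformed acetal that the ring closure depends on. Ketone 19 lacks the sensitive vinylogous ester. The forward step needs enolisation toward C4 only (silyl enol ether 20) and a dehydrogenation in which C3a–H is the only β-hydrogen.

**Allyl group (19 ⇒ 18 ⇒ 17 ⇒ 16).** The terminal C=C of the allyl group is cut back to aldehyde 18 and then to the acetate arm of keto ester 16. Direct allylation of a C5 ketone would compete between C4 and C6 and would give no acceptor for ring formation. The forward sequence must tell ketone from ester: reduce both (17), oxidise both (18), then methylenate the aldehyde selectively.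

**C5–C6 (16 ⇒ 15).** This is the strategic cut. It opens the carbocycle to aldehyde enoate 15 and delivers the C5 ketone and the C6 substituent in one bond. An aldol or alkylation closure at C6–C7 or C4–C5 would need extra redox steps. The forward reaction must add the acyl anion equivalent 1,4 without losing the β-alkoxide O3.

**The two arms (15 ⇒ 14 ⇒ 12 + 13).** The enoate comes from cross-metathesis of an allyl group with methyl acrylate 13. The aldehyde is kept as a dimethyl acetal until just before the key step. Two free aldehydes on near-identical arms could not be told apart, and these two masks are orthogonal from the start.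

**Methylene acetal (12 ⇒ 11).** The O1–C2 and O3–C2 bonds are cut to the syn diol 11. The closure must be run under base, because acid would draw the pendant dimethyl acetal into a furanoside.

**C8–CH2Ar (11 ⇒ 8 + 10, 10 from 9).** Opening epoxide 8 at C8 with benzylmagnesium reagent 10 (made from chloride 9) creates C8 with inversion and frees the C7a hydroxyl. The more obvious dihydroxylation across C7a–C3a would need an (E)-trisubstituted alkene with the branched stereogenic chain on its fully substituted carbon, and no olefination gives that geometry reliably. In 8 one oxirane carries C7a and C8 together.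

**Epoxide (8 ⇒ 7).** The C7a–O and C8–O bonds are cut to dienol 7. The required isomer is the threo epoxy alcohol. Hydroxyl-directed epoxidation of a 2-substituted secondary allylic alcohol gives the erythro series, so the oxygen must come from a chiral dioxirane under reagent control.

**C7a–C7 (7 ⇒ 5 + 6).** The allyl group is removed as allylmagnesium bromide 6, leaving propargylic alcohol 5. Hydroxyl-assisted anti-carbomagnesiation sets the alkene geometry (methyl trans to the carbinol) by mechanism, not by steric bias.

**Carbinol and chain (5 ⇒ 4 ⇒ 2 + 3; 2 ⇒ 1).** The C3a carbinol comes from asymmetric transfer hydrogenation of ynone 4. The ynone comes from Weinreb amide 2 and propynylmagnesium bromide 3, and 2 from commercial ester 1, which already contains C4, C5 and the aldehyde mask.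

## Roads not taken

Alternative 1: The cut is C7–C7a, with a temporary O1–C5 lactone bond. SmI2 (divalent samarium) would reduce ketone A2 to a ketyl that adds to the methylene carbon of acrylate A3, and the alkoxide would close lactone A1. A1 already holds oxygenated C7a, C6 with its allyl group and C5 as a carbonyl. Ketal hydrolysis, Claisen-type closure of the methyl ketone enolate onto the lactone carbonyl and O,O-methylenation would finish. Its merits are convergence, an allyl group present from the start, and an enol ether that arises from a 1,3-dione, so there is no late dehydrogenation and no β-alkoxy aldehyde. It would need roughly half the steps of the chosen plan, which is a clear advantage. Its weak points are stereochemical. C7a would rest only on 1,2-induction from C8 in the ketyl addition, and the sense (Felkin or chelation through the ketal oxygens) cannot be predicted. C8 in A2 is α to a ketone and can epimerise. The ring closure asks a hindered enolate to attack a lactone that releases a tertiary alkoxide β to the new ketone. Against the shorter count the chosen plan sets a catalyst-controlled epoxidation and a stereospecific opening that fix C7a and C8 together with a predictable sense.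

Alternative 2: The cut is C6–C7 and C4=C5. The enamine of aldehyde A5 with a diarylprolinol silyl ether would add to the methylene of enone A6, and intramolecular aldol condensation would give cyclohexenone A4. This builds the carbocycle in one operation from two simple pieces and sets C6 under catalyst control, faster than the chosen plan builds its ring. But A4 has its carbonyl on C3a, no oxygen on C5 and a C–H at C7a. The quaternary carbinol would have to come from a late α-hydroxylation of a hindered tertiary carbon on the face cis to the allyl group, which nothing in the substrate favours. The carbonyl would then have to be moved to C5. A6 is also an α-methylene ketone whose γ-stereocentre C8 can be lost by isomerisation into conjugation. The early saving is likely to be used up by these oxidations, whereas the chosen plan makes the oxygenated C7a/C8 pair first.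

Alternative 3: The cut is O1–C2 and O3–C3a on para-quinol A8. A chiral phosphoric acid would form the hemiacetal of the tertiary hydroxyl with formaldehyde A9, and the hemiacetal oxygen would add to one enone β-carbon to give A7. Conjugate reduction with enolate allylation at C6, then dehydrogenation toward C4, would complete the target. This is the shortest road of all. One catalytic step gives both ring oxygens, C7a and the C5 ketone, and the remaining enone is a regiospecific handle for C6. It shares its last step with the chosen plan. Its risks are that formaldehyde is the least organised aldehyde partner for such a cascade, and that the two enone arms of A8 differ only through the remote C8 centre, so the catalyst alone must set C7a relative to C8. A8 also needs a separately made benzylic stereocentre. The chosen plan is longer; what it offers in return is that C7a and C8 come from one oxirane by stereospecific chemistry and the acetal is made from a defined diol.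

Key step: step 10

Assumption: the L-configured fructose-type epoxidation ketone and the (5aS,10bR) aminoindanol triazolium salt are taken as purchasable, the latter is assumed to be the antipode matched to 15, and chloride 9 is used instead of the bromide because it gives less homocoupling on Grignard formation.

Step 1
Reactants: 1 methyl 3,3-dimethoxypropanoate
Product: 2 N,3,3-trimethoxy-N-methylpropanamide
Conditions: MeNH(OMe)·HCl (1.5 equiv), i-PrMgCl (3 equiv), THF, −20 to 0 °C
Reagents that add atoms: N,O-dimethylhydroxylamine hydrochloride, CNOC.Cl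
Why: Weinreb amide formation: the chloromagnesium amide of N,O-dimethylhydroxylamine displaces methoxide from the ester, and the basic anhydrous conditions leave the dimethyl acetal untouched.

Step 2
Reactants: 2 N,3,3-trimethoxy-N-methylpropanamide; 3 prop-1-yn-1-ylmagnesium bromide
Product: 4 6,6-dimethoxyhex-2-yn-4-one
Conditions: 3 (1.3 equiv), THF, 0 °C; aq. NH4Cl
Reagents that add atoms: none
Why: Weinreb ketone synthesis: the alkynyl Grignard adds once and the magnesium-chelated tetrahedral adduct survives until work-up, so the ynone forms without over-addition.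

Step 3
Reactants: 4 6,6-dimethoxyhex-2-yn-4-one
Product: 5 (4R)-6,6-dimethoxyhex-2-yn-4-ol
Conditions: Ru[(R,R)-TsDPEN](p-cymene) (0.5 mol%), i-PrOH, rt
Reagents that add atoms: none
Why: Noyori asymmetric transfer hydrogenation of an alkynyl ketone: the alkyne takes the place of the aryl group in the bifunctional transition state, so the (R,R)-ligand should give the (R)-carbinol that becomes C3a. The base-free amido catalyst avoids loss of methanol from the β-keto acetal.

Step 4
Reactants: 5 (4R)-6,6-dimethoxyhex-2-yn-4-ol; 6 allylmagnesium bromide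
Product: 7 (2E,4R)-6,6-dimethoxy-3-(prop-2-en-1-yl)hex-2-en-4-ol
Conditions: 6 (3.5 equiv), Et2O, 0 °C to reflux; aq. NH4Cl
Reagents that add atoms: none
Why: Hydroxyl-assisted anti-carbomagnesiation of a propargylic alcohol: the magnesium alkoxide directs allyl to the proximal alkyne carbon (future C7a) and magnesium ends on the distal carbon inside a five-membered chelate. Protonation therefore leaves the methyl group trans to the carbinol carbon and cis to allyl (E), which fixes the geometry that later defines C8.

Step 5
Reactants: 7 (2E,4R)-6,6-dimethoxy-3-(prop-2-en-1-yl)hex-2-en-4-ol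
Product: 8 (1R)-3,3-dimethoxy-1-[(2S,3S)-3-methyl-2-(prop-2-en-1-yl)oxiran-2-yl]propan-1-ol
Conditions: ent-Shi ketone (1,2:4,5-di-O-isopropylidene-β-L-erythro-2,3-hexodiulo-2,6-pyranose, 30 mol%), KHSO5 (as Oxone), K2CO3, Bu4NHSO4 (cat.), MeCN/CH2(OMe)2/aq. Na2B4O7 buffer, 0 °C
Reagents that add atoms: potassium peroxymonosulfate, [K+].[O-]S(=O)(=O)OO
Why: Shi asymmetric epoxidation: the chiral dioxirane attacks the electron-rich trisubstituted alkene through a spiro transition state and leaves the terminal allyl alkene alone. By that model the L-configured ketone delivers oxygen to the face that gives the (2S,3S)-oxirane, which is the threo epoxy alcohol (C7a set, C8 set in invertible form). Reagent control is used because hydroxyl-directed epoxidation of this 2-substituted allylic alcohol would give the erythro isomer.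

Step 6
Reactants: 8 (1R)-3,3-dimethoxy-1-[(2S,3S)-3-methyl-2-(prop-2-en-1-yl)oxiran-2-yl]propan-1-ol; 9 3,4,5-trimethoxybenzyl chloride
Product: 11 (4R,5R)-7,7-dimethoxy-4-[(2S)-1-(3,4,5-trimethoxyphenyl)propan-2-yl]hept-1-ene-4,5-diol, via 3,4,5-trimethoxybenzylmagnesium chloride 10 (not isolated)
Conditions: 9, Mg, THF, 0 °C; separately 8, i-PrMgCl (1 equiv), THF, −30 °C; then 10 (2.5 equiv), CuI (10 mol%), −30 °C to rt; aq. NH4Cl
Reagents that add atoms: none
Why: Copper-catalysed SN2 opening of an epoxide by a benzylic Grignard reagent: attack at the secondary carbon with inversion makes C8 (S) and releases the tertiary C7a hydroxyl with its configuration intact. The fully substituted neighbouring carbon blocks attack at C7a and Payne rearrangement of the magnesium alkoxide.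

Step 7
Reactants: 11 (4R,5R)-7,7-dimethoxy-4-[(2S)-1-(3,4,5-trimethoxyphenyl)propan-2-yl]hept-1-ene-4,5-diol
Product: 12 (4R,5R)-5-(2,2-dimethoxyethyl)-4-(prop-2-en-1-yl)-4-[(2S)-1-(3,4,5-trimethoxyphenyl)propan-2-yl]-1,3-dioxolane
Conditions: NaH (2.5 equiv), CH2Br2 (1.5 equiv), DMF, 0 to 40 °C
Reagents that add atoms: dibromomethane, BrCBr
Why: Methylene acetal formation by double Williamson alkylation of the diol dianion; the five-membered closure is fast. Base is chosen because acid-catalysed acetalisation would draw the dimethyl acetal into a furanoside with the C7a hydroxyl.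

Step 8
Reactants: 12 (4R,5R)-5-(2,2-dimethoxyethyl)-4-(prop-2-en-1-yl)-4-[(2S)-1-(3,4,5-trimethoxyphenyl)propan-2-yl]-1,3-dioxolane; 13 methyl acrylate
Product: 14 methyl (2E)-4-[(4R,5R)-5-(2,2-dimethoxyethyl)-4-[(2S)-1-(3,4,5-trimethoxyphenyl)propan-2-yl]-1,3-dioxolan-4-yl]but-2-enoate
Conditions: 13 (5 equiv), second-generation Hoveyda–Grubbs catalyst RuCl2(H2IMes)(=CH-C6H4-2-O-i-Pr) (5 mol%), CH2Cl2, 40 °C
Reagents that add atoms: none
Why: Olefin cross-metathesis of a terminal alkene with excess acrylate gives the (E)-enoate; the acetals and the arene are inert to the ruthenium carbene.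

Step 9
Reactants: 14 methyl (2E)-4-[(4R,5R)-5-(2,2-dimethoxyethyl)-4-[(2S)-1-(3,4,5-trimethoxyphenyl)propan-2-yl]-1,3-dioxolan-4-yl]but-2-enoate
Product: 15 methyl (2E)-4-[(4R,5R)-5-(2-oxoethyl)-4-[(2S)-1-(3,4,5-trimethoxyphenyl)propan-2-yl]-1,3-dioxolan-4-yl]but-2-enoate
Conditions: 1 M aq. HCl, THF, rt
Reagents that add atoms: water, O
Why: Acid-catalysed hydrolysis of the dimethyl acetal; the formaldehyde-derived dioxolane hydrolyses far more slowly, and the mild conditions avoid β-elimination of O3 from the new aldehyde.

Step 10
Reactants: 15 methyl (2E)-4-[(4R,5R)-5-(2-oxoethyl)-4-[(2S)-1-(3,4,5-trimethoxyphenyl)propan-2-yl]-1,3-dioxolan-4-yl]but-2-enoate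
Product: 16 methyl 2-[(3aR,6S,7aR)-5-oxo-7a-[(2S)-1-(3,4,5-trimethoxyphenyl)propan-2-yl]hexahydro-1,3-benzodioxol-6-yl]acetate
Conditions: (5aS,10bR)-2-(pentafluorophenyl)-5a,10b-dihydro-4H,6H-indeno[2,1-b][1,2,4]triazolo[4,3-d][1,4]oxazin-2-ium tetrafluoroborate (20 mol%), Et3N (20 mol%), toluene, rt
Reagents that add atoms: none
Why: Intramolecular Stetter reaction: the triazolylidene adds to the C5 aldehyde, proton transfer gives the Breslow enaminol (an acyl anion equivalent), this adds to the enoate β-carbon C6, and proton transfer with loss of the carbene releases the 1,4-keto ester. The closest known reaction type is the enantioselective intramolecular Stetter cyclisation of aldehydes onto tethered α,β-unsaturated esters with aminoindanol-derived N-aryl triazolium salts. The cyclohexanone closes 6-exo-trig; the cis-dioxolane already fixes C3a and C7a and turns both arms to one face, which offsets the slower closure of six-membered rings from aliphatic aldehydes. C6 is the only new stereocentre and is set by the enoate face that the chiral enaminol attacks, with the catalyst antipode chosen so that the acetate arm ends cis to O1 and trans to the side chain (6S here, 6R once the arm is allyl). The step needs conjugate addition at C6 to run ahead of E1cB loss of the β-alkoxide O3 and ahead of aldol or benzoin-type self-condensation; the acidic pentafluorophenyl triazolium allows a weak amine base in substoichiometric amount, and the (E)-acrylate is a strong intramolecular acceptor. Because C6 stays α to the ketone, a mismatch at this centre can still be corrected by equilibration at the end of the route.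

Step 11
Reactants: 16 methyl 2-[(3aR,6S,7aR)-5-oxo-7a-[(2S)-1-(3,4,5-trimethoxyphenyl)propan-2-yl]hexahydro-1,3-benzodioxol-6-yl]acetate
Product: 17 (3aR,6R,7aR)-6-(2-hydroxyethyl)-7a-[(2S)-1-(3,4,5-trimethoxyphenyl)propan-2-yl]hexahydro-1,3-benzodioxol-5-ol (mixture of C5 epimers)
Conditions: LiAlH4 (2 equiv), THF, 0 °C
Reagents that add atoms: none
Why: Hydride reduction of ketone and ester gives the diol; the C5 carbinol configuration does not matter because it is reoxidised, and the acetal is inert.

Step 12
Reactants: 17 (3aR,6R,7aR)-6-(2-hydroxyethyl)-7a-[(2S)-1-(3,4,5-trimethoxyphenyl)propan-2-yl]hexahydro-1,3-benzodioxol-5-ol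
Product: 18 2-[(3aR,6S,7aR)-5-oxo-7a-[(2S)-1-(3,4,5-trimethoxyphenyl)propan-2-yl]hexahydro-1,3-benzodioxol-6-yl]acetaldehyde
Conditions: Dess–Martin periodinane (2.5 equiv), CH2Cl2, rt
Reagents that add atoms: none
Why: Dess–Martin oxidation of the primary and secondary alcohols returns the C5 ketone and gives the aldehyde without base that could open the β-alkoxy ketone or epimerise C6.

Step 13
Reactants: 18 2-[(3aR,6S,7aR)-5-oxo-7a-[(2S)-1-(3,4,5-trimethoxyphenyl)propan-2-yl]hexahydro-1,3-benzodioxol-6-yl]acetaldehyde
Product: 19 (3aR,6R,7aR)-6-(prop-2-en-1-yl)-7a-[(2S)-1-(3,4,5-trimethoxyphenyl)propan-2-yl]hexahydro-1,3-benzodioxol-5-one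
Conditions: Ph3PCH3Br (1.1 equiv), KN(SiMe3)2 (1.05 equiv), THF, 0 °C; then 18, −78 to 0 °C
Reagents that add atoms: methyltriphenylphosphonium bromide, C[P+](c1ccccc1)(c1ccccc1)c1ccccc1.[Br-]
Why: Wittig methylenation: one equivalent of the unstabilised ylide at low temperature reacts with the aldehyde much faster than with the α-branched ketone, which completes the allyl group.

Step 14
Reactants: 19 (3aR,6R,7aR)-6-(prop-2-en-1-yl)-7a-[(2S)-1-(3,4,5-trimethoxyphenyl)propan-2-yl]hexahydro-1,3-benzodioxol-5-one
Product: 20 trimethyl{[(3aR,6R,7aR)-6-(prop-2-en-1-yl)-7a-[(2S)-1-(3,4,5-trimethoxyphenyl)propan-2-yl]-3a,6,7,7a-tetrahydro-1,3-benzodioxol-5-yl]oxy}silane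
Conditions: LiN(i-Pr)2 (1.1 equiv), Me3SiCl (3 equiv), THF, −78 °C
Reagents that add atoms: chlorotrimethylsilane, C[Si](C)(C)Cl
Why: Kinetic deprotonation at the less substituted α-carbon C4 with in situ silylation gives the C4=C5 silyl enol ether; the low temperature and immediate trapping suppress loss of the β-alkoxide O3 and leave C6 untouched.

Step 15
Reactants: 20 trimethyl{[(3aR,6R,7aR)-6-(prop-2-en-1-yl)-7a-[(2S)-1-(3,4,5-trimethoxyphenyl)propan-2-yl]-3a,6,7,7a-tetrahydro-1,3-benzodioxol-5-yl]oxy}silane
Product: 21 (6R,7aR)-6-(prop-2-en-1-yl)-7a-[(2S)-1-(3,4,5-trimethoxyphenyl)propan-2-yl]-7,7a-dihydro-1,3-benzodioxol-5(6H)-one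
Conditions: Pd(OAc)2 (1.1 equiv), MeCN, rt
Reagents that add atoms: none
Why: Saegusa–Ito oxidation: the silyl enol ether gives a palladium enolate at C4 and syn β-hydride elimination of the only β-hydrogen (C3a–H) forms the C3a=C4 bond of the vinylogous ester. C6 ends in the arrangement expected to be thermodynamically preferred (allyl equatorial, trans to the side chain).

Compound list

1 | methyl 3,3-dimethoxypropanoate | COC(=O)CC(OC)OC | starting material
2 | N,3,3-trimethoxy-N-methylpropanamide | CON(C)C(=O)CC(OC)OC | intermediate
3 | prop-1-yn-1-ylmagnesium bromide | CC#C[Mg]Br | starting material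
4 | 6,6-dimethoxyhex-2-yn-4-one | CC#CC(=O)CC(OC)OC | intermediate
5 | (4R)-6,6-dimethoxyhex-2-yn-4-ol | CC#C[C@H](O)CC(OC)OC | intermediate
6 | allylmagnesium bromide | C=CC[Mg]Br | starting material
7 | (2E,4R)-6,6-dimethoxy-3-(prop-2-en-1-yl)hex-2-en-4-ol | C/C=C(\CC=C)[C@H](O)CC(OC)OC | intermediate
8 | (1R)-3,3-dimethoxy-1-[(2S,3S)-3-methyl-2-(prop-2-en-1-yl)oxiran-2-yl]propan-1-ol | C=CC[C@]1(O[C@H]1C)[C@H](O)CC(OC)OC | intermediate
9 | 3,4,5-trimethoxybenzyl chloride | COc1cc(CCl)cc(OC)c1OC | starting material
10 | 3,4,5-trimethoxybenzylmagnesium chloride | COc1cc(C[Mg]Cl)cc(OC)c1OC | intermediate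
11 | (4R,5R)-7,7-dimethoxy-4-[(2S)-1-(3,4,5-trimethoxyphenyl)propan-2-yl]hept-1-ene-4,5-diol | C=CC[C@@](O)([C@@H](C)Cc1cc(OC)c(OC)c(OC)c1)[C@H](O)CC(OC)OC | intermediate
12 | (4R,5R)-5-(2,2-dimethoxyethyl)-4-(prop-2-en-1-yl)-4-[(2S)-1-(3,4,5-trimethoxyphenyl)propan-2-yl]-1,3-dioxolane | C=CC[C@]1([C@@H](C)Cc2cc(OC)c(OC)c(OC)c2)OCO[C@@H]1CC(OC)OC | intermediate
13 | methyl acrylate | C=CC(=O)OC | starting material
14 | methyl (2E)-4-[(4R,5R)-5-(2,2-dimethoxyethyl)-4-[(2S)-1-(3,4,5-trimethoxyphenyl)propan-2-yl]-1,3-dioxolan-4-yl]but-2-enoate | COC(=O)/C=C/C[C@]1([C@@H](C)Cc2cc(OC)c(OC)c(OC)c2)OCO[C@@H]1CC(OC)OC | intermediate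
15 | methyl (2E)-4-[(4R,5R)-5-(2-oxoethyl)-4-[(2S)-1-(3,4,5-trimethoxyphenyl)propan-2-yl]-1,3-dioxolan-4-yl]but-2-enoate | COC(=O)/C=C/C[C@]1([C@@H](C)Cc2cc(OC)c(OC)c(OC)c2)OCO[C@@H]1CC=O | intermediate
16 | methyl 2-[(3aR,6S,7aR)-5-oxo-7a-[(2S)-1-(3,4,5-trimethoxyphenyl)propan-2-yl]hexahydro-1,3-benzodioxol-6-yl]acetate | COC(=O)C[C@@H]1C[C@]2([C@@H](C)Cc3cc(OC)c(OC)c(OC)c3)OCO[C@@H]2CC1=O | intermediate
17 | (3aR,6R,7aR)-6-(2-hydroxyethyl)-7a-[(2S)-1-(3,4,5-trimethoxyphenyl)propan-2-yl]hexahydro-1,3-benzodioxol-5-ol (C5 epimers) | OCC[C@@H]1C[C@]2([C@@H](C)Cc3cc(OC)c(OC)c(OC)c3)OCO[C@@H]2CC1O | intermediate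
18 | 2-[(3aR,6S,7aR)-5-oxo-7a-[(2S)-1-(3,4,5-trimethoxyphenyl)propan-2-yl]hexahydro-1,3-benzodioxol-6-yl]acetaldehyde | O=CC[C@@H]1C[C@]2([C@@H](C)Cc3cc(OC)c(OC)c(OC)c3)OCO[C@@H]2CC1=O | intermediate
19 | (3aR,6R,7aR)-6-(prop-2-en-1-yl)-7a-[(2S)-1-(3,4,5-trimethoxyphenyl)propan-2-yl]hexahydro-1,3-benzodioxol-5-one | C=CC[C@@H]1C[C@]2([C@@H](C)Cc3cc(OC)c(OC)c(OC)c3)OCO[C@@H]2CC1=O | intermediate
20 | trimethyl{[(3aR,6R,7aR)-6-(prop-2-en-1-yl)-7a-[(2S)-1-(3,4,5-trimethoxyphenyl)propan-2-yl]-3a,6,7,7a-tetrahydro-1,3-benzodioxol-5-yl]oxy}silane | C=CC[C@@H]1C[C@]2([C@@H](C)Cc3cc(OC)c(OC)c(OC)c3)OCO[C@@H]2C=C1O[Si](C)(C)C | intermediate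
21 | (6R,7aR)-6-(prop-2-en-1-yl)-7a-[(2S)-1-(3,4,5-trimethoxyphenyl)propan-2-yl]-7,7a-dihydro-1,3-benzodioxol-5(6H)-one | C=CC[C@@H]1C[C@]2([C@@H](C)Cc3cc(OC)c(OC)c(OC)c3)OCOC2=CC1=O | target

Total step count: 15. Longest linear sequence: 15 steps (1 to 21); reagent 10 is made in the flask of step 6.

Least certain steps

Step 10 (key step). The likely failures are E1cB loss of the β-alkoxide O3 from the aldehyde with opening of the dioxolane, slow 6-exo closure of an aliphatic acyl anion equivalent that lets aldol or benzoin-type self-condensation compete, and poor facial selectivity at C6 if catalyst and substrate are mismatched. A chair with the side chain equatorial would place the acetate arm cis to it, so the substrate's own bias may oppose the wanted epimer; this last failure is tolerable because C6 can be equilibrated in 21.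

Step 5. The resident carbinol may oppose the catalyst (mismatched pairing) and erode facial selectivity, the secondary alcohol may be over-oxidised, and the ketone catalyst may decompose by Baeyer–Villiger oxidation. The fallback uses substrate direction and corrects C3a afterwards. It sets out from 4: reduction with the (S,S)-catalyst gives (4S)-6,6-dimethoxyhex-2-yn-4-ol F1, and allylmagnesiation as in step 4 gives (2E,4S)-6,6-dimethoxy-3-(prop-2-en-1-yl)hex-2-en-4-ol F2. Hydroxyl-directed epoxidation with VO(acac)2 and t-BuOOH then gives the erythro isomer (1S)-3,3-dimethoxy-1-[(2S,3S)-3-methyl-2-(prop-2-en-1-yl)oxiran-2-yl]propan-1-ol F3, which has the required oxirane but the opposite carbinol. Mitsunobu inversion (4-nitrobenzoic acid, PPh3, diisopropyl azodicarboxylate) gives (1R)-3,3-dimethoxy-1-[(2R,3S)-3-methyl-2-(prop-2-en-1-yl)oxiran-2-yl]propyl 4-nitrobenzoate F4, and methanolysis (K2CO3, MeOH) comes back to the route at 8.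

Step 6. Opening of the hindered trisubstituted epoxide may be sluggish, the benzylic Grignard may homocouple, and base may isomerise the epoxide to an allylic alcohol. The fallback replaces the Grignard by a sulfone-stabilised carbanion that can be used in excess. It sets out from 8: lithiated 3,4,5-trimethoxybenzyl phenyl sulfone in THF/DMPU opens the epoxide at C8 to give (4R,5R)-4-[(2R)-1-(benzenesulfonyl)-1-(3,4,5-trimethoxyphenyl)propan-2-yl]-7,7-dimethoxyhept-1-ene-4,5-diol F5, and reductive desulfonylation (Mg, MeOH) returns to the route at 11.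

Step 4. Carbometallation of the internal alkyne may stop short, allyl may be delivered to the distal carbon, and competing syn addition may erode the geometry. The fallback sets the geometry by hydrometallation. It sets out from 5: hydroxyl-directed trans-hydrostannation with [Cp*RuCl]4 and Bu3SnH gives (2Z,4R)-6,6-dimethoxy-3-(tributylstannyl)hex-2-en-4-ol F6, and Stille allylation with allyl bromide (Pd(PPh3)4, CuI) returns to the route at 7.

Step 14 (with step 15). The C4 enolate may expel the β-alkoxide and open the dioxolane, enolisation may go toward C6, and in the palladium step the enolate may cyclise onto the allyl alkene. The fallback avoids strong base and palladium. It sets out from 19: enamine-mediated α-selenenylation (pyrrolidine catalyst, N-(phenylselanyl)phthalimide; the enamine forms toward the unsubstituted C4) gives (3aS,6R,7aR)-4-(phenylselanyl)-6-(prop-2-en-1-yl)-7a-[(2S)-1-(3,4,5-trimethoxyphenyl)propan-2-yl]hexahydro-1,3-benzodioxol-5-one F7. Oxidation with H2O2 and selenoxide syn-elimination through C3a–H arrives directly at 21.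

Further compounds

F1 | step 5 | (4S)-6,6-dimethoxyhex-2-yn-4-ol | CC#C[C@@H](O)CC(OC)OC
F2 | step 5 | (2E,4S)-6,6-dimethoxy-3-(prop-2-en-1-yl)hex-2-en-4-ol | C/C=C(\CC=C)[C@@H](O)CC(OC)OC
F3 | step 5 | (1S)-3,3-dimethoxy-1-[(2S,3S)-3-methyl-2-(prop-2-en-1-yl)oxiran-2-yl]propan-1-ol | C=CC[C@]1(O[C@H]1C)[C@@H](O)CC(OC)OC
F4 | step 5 | (1R)-3,3-dimethoxy-1-[(2R,3S)-3-methyl-2-(prop-2-en-1-yl)oxiran-2-yl]propyl 4-nitrobenzoate | C=CC[C@]1(O[C@H]1C)[C@H](OC(=O)c2ccc(cc2)[N+](=O)[O-])CC(OC)OC
F5 | step 6 | (4R,5R)-4-[(2R)-1-(benzenesulfonyl)-1-(3,4,5-trimethoxyphenyl)propan-2-yl]-7,7-dimethoxyhept-1-ene-4,5-diol (epimers at the sulfonyl carbon) | C=CC[C@@](O)([C@@H](C)C(c1cc(OC)c(OC)c(OC)c1)S(=O)(=O)c1ccccc1)[C@H](O)CC(OC)OC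
F6 | step 4 | (2Z,4R)-6,6-dimethoxy-3-(tributylstannyl)hex-2-en-4-ol | C/C=C(\[Sn](CCCC)(CCCC)CCCC)[C@H](O)CC(OC)OC
F7 | step 14 | (3aS,6R,7aR)-4-(phenylselanyl)-6-(prop-2-en-1-yl)-7a-[(2S)-1-(3,4,5-trimethoxyphenyl)propan-2-yl]hexahydro-1,3-benzodioxol-5-one (C4 epimers) | C=CC[C@@H]1C[C@]2([C@@H](C)Cc3cc(OC)c(OC)c(OC)c3)OCO[C@@H]2C([Se]c4ccccc4)C1=O
A1 | alternative 1 | (3R,5R)-5-(1,1-dimethoxyethyl)-3-(prop-2-en-1-yl)-5-[(2S)-1-(3,4,5-trimethoxyphenyl)propan-2-yl]oxolan-2-one | C=CC[C@@H]1C[C@](C(C)(OC)OC)([C@@H](C)Cc2cc(OC)c(OC)c(OC)c2)OC1=O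
A2 | alternative 1 | (4S)-2,2-dimethoxy-4-methyl-5-(3,4,5-trimethoxyphenyl)pentan-3-one | COC(C)(OC)C(=O)[C@@H](C)Cc1cc(OC)c(OC)c(OC)c1
A3 | alternative 1 | methyl 2-methylidenepent-4-enoate | C=CCC(=C)C(=O)OC
A4 | alternative 2 | (4R,6R)-4-(prop-2-en-1-yl)-6-[(2S)-1-(3,4,5-trimethoxyphenyl)propan-2-yl]cyclohex-2-en-1-one | C=CC[C@@H]1C[C@H]([C@@H](C)Cc2cc(OC)c(OC)c(OC)c2)C(=O)C=C1
A5 | alternative 2 | pent-4-enal | C=CCCC=O
A6 | alternative 2 | (4S)-4-methyl-3-methylidene-5-(3,4,5-trimethoxyphenyl)pentan-2-one | CC(=O)C(=C)[C@@H](C)Cc1cc(OC)c(OC)c(OC)c1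
A7 | alternative 3 | (3aR,7aS)-7a-[(2S)-1-(3,4,5-trimethoxyphenyl)propan-2-yl]-3a,4-dihydro-1,3-benzodioxol-5(7aH)-one | O=C1C=C[C@]2([C@@H](C)Cc3cc(OC)c(OC)c(OC)c3)OCO[C@@H]2C1
A8 | alternative 3 | 4-hydroxy-4-[(2S)-1-(3,4,5-trimethoxyphenyl)propan-2-yl]cyclohexa-2,5-dien-1-one | O=C1C=CC(O)([C@@H](C)Cc2cc(OC)c(OC)c(OC)c2)C=C1
A9 | alternative 3 | formaldehyde | C=O
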